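The runs are simulated on assumed constants.

Whoever keeps the books of the reagent starts from the winter run, in which the reagent itself was never read.

| setting | winter | flask |
|---|---|---|
| left-handed substrate | 0.89 M | 0.89 M |
| right-handed substrate | 0.89 M | 0.89 M |
| reagent | 1.07 M | 1.07 M |
| free catalyst | 8.4 mM | 5.6 mM |
| remark | run made earlier |  |
| time |  | 4.0 d |

- winter (time / h: left-handed product / %, right-handed product / %, left-handed substrate / %): 2.50: 4.1, 0.7, 44.6; 4.00: 7.8, 3.5, 40.4; 8.00: 10.1, 4.9, 40.1; 15.0: 13.6, 6.0, 36.0; 30.0: 12.9, 9.1, 34.2

(scatter of a reading: 1 percentage point)

- free catalyst is single-handed; left-handed substrate and right-handed substrate are mirror images of each other, charged as a racemate, each of them at the stated concentration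
- the numbers in the tables scatter by 1 percentage point (one standard deviation)
- an excess is the difference of the two amounts in percent of their sum
- an excess is below zero if the other one leads
- no earlier run changes the charge of free catalyst; that part of a forecast is a guess

* excess of left-handed product over right-handed product in the product at 2.0 h
* excess of left-handed product over right-handed product in the product at 4.0 d
* part of the left-handed substrate and right-handed substrate charged together that has reacted at 4.0 d

I assume one reagent per product. The winter account for c(reagent) at 30.0 h then reads:

charged: 1.07 M
in both products: 0.392 M
unbooked, not read: 0.678 M

The product entry moves little late in the winter run: the sum of both products goes from 19.6% at 15.0 h to 22.0% at 30.0 h. So I treat that sum as the large thing and follow the small correction on it, the lead of left-handed product over right-handed product: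

lead: 7.6 percentage points, then 3.8 points

That is a fall to half. Call 15.0 h the half-life of the lead: the time in which the lead halves while the product sum stands nearly still. It is a rough reading, since each lead carries the scatter of two readings.

I carry it to the new flask, and that is a guess, since no earlier run changes the free catalyst. From 30.0 h to 4.0 d the lead halves 4.40 times:

lead at the end: 0.18 points
excess, over the winter sum: 0.818%

For the early excess and the conversion I reckon nothing of my own.

The forecast gives 40%, 27% and 19%, and it says that the fall of the excess at 30.0 h hints at “a racemic background or racemisation”. My excess lies below its low end of 14%.

The flask gives 56.2%, 1.38% and 20.9%.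

    reagent + free catalyst + left-handed substrate → free catalyst + left-handed product (k = 6.20 M⁻² h⁻¹)
    reagent + free catalyst + right-handed substrate → free catalyst + right-handed product (k = 1.50 M⁻² h⁻¹)
    left-handed product ⇌ right-handed product (k = 0.0330 h⁻¹)
    reagent + free catalyst → spent catalyst (k = 0.0240 M⁻¹ h⁻¹)
    2 reagent → self-condensation product (k = 0.0680 M⁻¹ h⁻¹)

At 4.0 d the excess of the flask stands 26 points below the forecast, and my own reckoning gave 0.818%. The half-life of left-handed product by the forward racemisation step alone, 0.88 d at 0.155 d, is shorter than the 4.0 d of the flask, and at the end the flask holds 10.6% left-handed product beside 10.3% right-handed product. Carried to a neighbour flask charged with 0.0034 M free catalyst, the half-life of the lead 15.0 h, started from the winter lead and divided by the winter sum, gives the same 0.818%. That neighbour stands at an excess of 1.93%.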